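**Retrosynthetic overview**

1. The stearate ester C–O bond is made last, by acylation of the benzylic alcohol on C7 (benzoxepine locants: O1, C2, C3 with its exocyclic CH2, C4, C5, C5a, C6–C9, C9a).
2. The C7 carbinol carbon is carried as a tert-butyl ester. It sits para to C9a, so at the ester oxidation level it makes C9a–F an SNAr electrophile; a hydride reduction later returns it to the level of the target.
3. Key disconnection O1–C9a: the oxepine ring (the only ring to be built; the benzene ring is bought) closes by a light-gated SNAr of an open-chain E-dienol aryl fluoride. The aryl-diene chromophore C5a–C5=C4–C3(=CH2) accepts triplet energy, so the cis C4=C5 geometry the ring requires is generated in the flask and no alkene stereocontrol is needed earlier.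
4. The dienol comes from 2-bromoallyl alcohol (C2, C3, exocyclic CH2; Suzuki–Miyaura, C3–C4 bond) and a vinyl boronate (C4, C5; Mizoroki–Heck, C5–C5a bond) on tert-butyl 3-bromo-4-fluorobenzoate.

Key step: step 3

Remark: the target has no stereocentre; its only stereochemical element, the cis C4=C5 double bond, is enforced by the seven-membered ring.

**Route**

Step 1
Reactants: 1 tert-butyl 3-bromo-4-fluorobenzoate; 2 4,4,5,5-tetramethyl-2-vinyl-1,3,2-dioxaborolane (vinylboronic acid pinacol ester)
Product: 3 tert-butyl 4-fluoro-3-[(E)-2-(4,4,5,5-tetramethyl-1,3,2-dioxaborolan-2-yl)ethenyl]benzoate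
Conditions: Pd2(dba)3 (2 mol%), P(tBu)3·HBF4 (8 mol%), Cy2NMe (1.5 equiv), toluene, 80 °C
Reagents that add atoms: 2 4,4,5,5-tetramethyl-2-vinyl-1,3,2-dioxaborolane, C=CB1OC(C)(C)C(C)(C)O1
Why: Mizoroki–Heck reaction in which the electron-poor aryl bromide adds to zerovalent palladium, the aryl group is delivered to the terminal vinyl carbon and syn β-hydride elimination should give the E alkenyl boronate, while an amine base free of oxygen nucleophiles keeps the competing transmetalation silent; the C–F bond and the tert-butyl ester are inert, and the alkene geometry is in any case irrelevant for step 3.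

Step 2
Reactants: 3 tert-butyl 4-fluoro-3-[(E)-2-(4,4,5,5-tetramethyl-1,3,2-dioxaborolan-2-yl)ethenyl]benzoate; 4 2-bromoprop-2-en-1-ol
Product: 5 tert-butyl 4-fluoro-3-[(1E)-3-(hydroxymethyl)buta-1,3-dien-1-yl]benzoate
Conditions: PdCl2(dppf) (5 mol%), K2CO3 (3 equiv), THF/H2O (4:1), 60 °C
Reagents that add atoms: 4 2-bromoprop-2-en-1-ol, OCC(Br)=C
Why: Suzuki–Miyaura coupling of an alkenyl boronate with a vinyl bromide, stereoretentive at the boronate carbon, which should form the C3–C4 bond of the 2-substituted diene; the aryl fluoride, the tert-butyl ester and the free allylic alcohol are not expected to react with aqueous carbonate at this temperature.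

Step 3
Reactants: 5 tert-butyl 4-fluoro-3-[(1E)-3-(hydroxymethyl)buta-1,3-dien-1-yl]benzoate
Product: 8 tert-butyl 3-methylidene-2,3-dihydro-1-benzoxepine-7-carboxylate, via Z-dienol 6 (not isolated), via potassium Z-alkoxide 7 (not isolated)
Conditions: Ir(ppy)3 (1 mol%), 450 nm LEDs, DMF (0.01 M), 25 °C; then KN(SiMe3)2 (1.05 equiv, slow addition) under continued irradiation, 25 to 40 °C
Reagents that add atoms: none
Why: Triplet energy transfer from photoexcited Ir(ppy)3 to the aryl-diene chromophore C5a–C5=C4–C3(=CH2) should give a twisted triplet that relaxes to both the E isomer 5 and the Z isomer 6; after deprotonation only the Z alkoxide 7 can bring O1 to C9a, where addition gives a Meisenheimer anion delocalised into the para ester on C7 and loss of fluoride restores the arene. The closest known reaction types are the sensitised E-to-Z isomerisation of styrenes coupled in one flask to a thermal cyclisation of the Z isomer (as in photocatalytic coumarin formation from E-cinnamates) and the SNAr etherification of 4-fluorobenzoate esters by alkoxides. The oxepine ring closes in a 7-exo-trig addition of O1 to the C9a=C9 bond of the arene followed by elimination of fluoride. No stereocentre is formed; the cis C4=C5 bond is supplied by the photochemical event and then locked by the ring, so any E/Z mixture of 5 should converge on one product. The step needs intramolecular over intermolecular substitution, secured by high dilution, by the inability of the E alkoxide to reach C9a and by continuous removal of the Z isomer from the photostationary mixture. It also needs O-arylation over acyl transfer and over attack by the base, secured by the hindered tert-butyl ester and by one equivalent of a non-nucleophilic amide base that is consumed at once by the alcohol.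

Step 4
Reactants: 8 tert-butyl 3-methylidene-2,3-dihydro-1-benzoxepine-7-carboxylate
Product: 9 (3-methylidene-2,3-dihydro-1-benzoxepin-7-yl)methanol
Conditions: LiAlH4 (1.5 equiv), THF, 0 °C; then Na2SO4·10H2O
Reagents that add atoms: none
Why: Hydride reduction of an ester to the primary alcohol with LiAlH4; the tert-butyl benzoate is the only electrophile, and the unactivated conjugated diene and the allyl aryl ether are not expected to react with aluminium hydride at 0 °C.

Step 5
Reactants: 9 (3-methylidene-2,3-dihydro-1-benzoxepin-7-yl)methanol; 10 octadecanoyl chloride (stearoyl chloride)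
Product: 11 (3-methylidene-2,3-dihydro-1-benzoxepin-7-yl)methyl octadecanoate
Conditions: octadecanoyl chloride (1.1 equiv), Et3N (1.5 equiv), DMAP (5 mol%), CH2Cl2, 0 °C to rt
Reagents that add atoms: 10 octadecanoyl chloride, CCCCCCCCCCCCCCCCCC(=O)Cl
Why: DMAP-catalysed acylation of a primary benzylic alcohol by an acid chloride (nucleophilic acyl substitution); the alcohol is the only nucleophile present and the diene and aryl ether are inert to these conditions.

**Compound list**

1 | tert-butyl 3-bromo-4-fluorobenzoate | CC(C)(C)OC(=O)c1ccc(F)c(Br)c1 | starting material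
2 | 4,4,5,5-tetramethyl-2-vinyl-1,3,2-dioxaborolane | C=CB1OC(C)(C)C(C)(C)O1 | starting material
3 | tert-butyl 4-fluoro-3-[(E)-2-(4,4,5,5-tetramethyl-1,3,2-dioxaborolan-2-yl)ethenyl]benzoate | CC(C)(C)OC(=O)c1ccc(F)c(/C=C/B2OC(C)(C)C(C)(C)O2)c1 | intermediate
4 | 2-bromoprop-2-en-1-ol | OCC(Br)=C | starting material
5 | tert-butyl 4-fluoro-3-[(1E)-3-(hydroxymethyl)buta-1,3-dien-1-yl]benzoate | CC(C)(C)OC(=O)c1ccc(F)c(/C=C/C(=C)CO)c1 | intermediate
6 | tert-butyl 4-fluoro-3-[(1Z)-3-(hydroxymethyl)buta-1,3-dien-1-yl]benzoate (formed in the flask, not isolated) | CC(C)(C)OC(=O)c1ccc(F)c(/C=C\C(=C)CO)c1 | intermediate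
7 | potassium 2-{(Z)-2-[5-(tert-butoxycarbonyl)-2-fluorophenyl]ethenyl}prop-2-en-1-olate (formed in the flask, not isolated) | CC(C)(C)OC(=O)c1ccc(F)c(/C=C\C(=C)C[O-])c1.[K+] | intermediate
8 | tert-butyl 3-methylidene-2,3-dihydro-1-benzoxepine-7-carboxylate | C=C1C=Cc2cc(C(=O)OC(C)(C)C)ccc2OC1 | intermediate
9 | (3-methylidene-2,3-dihydro-1-benzoxepin-7-yl)methanol | C=C1C=Cc2cc(CO)ccc2OC1 | intermediate
10 | octadecanoyl chloride | CCCCCCCCCCCCCCCCCC(=O)Cl | starting material
11 | (3-methylidene-2,3-dihydro-1-benzoxepin-7-yl)methyl octadecanoate | C=C1C=Cc2cc(COC(=O)CCCCCCCCCCCCCCCCC)ccc2OC1 | target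

**Step count**

Total steps: 5. Longest linear sequence: 5 steps (from 1 to 11).

**Steps most likely to fail**

Step 3 (key step). Triplet sensitisation of the diene may lead to [2+2] photodimerisation or to slow build-up of the Z isomer, so that intermolecular etherification of the E alkoxide or photodegradation of the product outruns ring closure. The fallback sets out from 3 and fixes the Z geometry by a stereospecific ionic sequence, then closes the ring in the dark. Bromine (CH2Cl2, −78 °C) should add anti to the alkenyl boronate to give the racemic dibromide tert-butyl 3-[(1S*,2R*)-1,2-dibromo-2-(4,4,5,5-tetramethyl-1,3,2-dioxaborolan-2-yl)ethyl]-4-fluorobenzoate F1, which is not isolated. Methoxide-induced anti elimination of boron and bromine (NaOMe, MeOH, 0 °C) should then give, with inversion of alkene geometry, tert-butyl 3-[(Z)-2-bromoethenyl]-4-fluorobenzoate F2. A stereoretentive Stille coupling of F2 with 2-(tributylstannyl)prop-2-en-1-ol (OCC(=C)[Sn](CCCC)(CCCC)CCCC; Pd2(dba)3, P(2-furyl)3, DMF, 50 °C) should give the Z-dienol 6, here isolated. Treatment of 6 with KN(SiMe3)2 in DMF at 25 to 60 °C without light should close the ring through 7 and return to the route at 8.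

Step 1. Transmetalation of the vinyl boronate to the arylpalladium bromide (Suzuki pathway) or insertion with the opposite regiochemistry may compete with the desired Heck pathway. The fallback sets out from 1 and deliberately uses the Suzuki pathway. Coupling of 1 with 2 under aqueous base (PdCl2(dppf), K2CO3, dioxane/H2O, 80 °C) should give tert-butyl 3-ethenyl-4-fluorobenzoate F3. A Mizoroki–Heck reaction of F3 with vinyl bromide 4 (Pd(OAc)2, P(o-tol)3, Et3N, MeCN, 80 °C) should then form the C4–C3 bond and return to the route at 5, bypassing 3.

Step 2. Protodeboronation of the alkenyl boronate under aqueous base, or Diels–Alder self-dimerisation of the 2-substituted diene at the coupling temperature, may erode the coupling. The fallback sets out from 3 and reverses the polarity of the partners. Iododeboronation with retention (NaOH, then I2, THF/H2O, 0 °C) should give tert-butyl 4-fluoro-3-[(E)-2-iodoethenyl]benzoate F4. A base-free Stille coupling of F4 with 2-(tributylstannyl)prop-2-en-1-ol at room temperature (Pd2(dba)3, P(2-furyl)3, DMF, 25 °C) should return to the route at 5.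

**Further compounds**

F1 | step 3 | tert-butyl 3-[(1S*,2R*)-1,2-dibromo-2-(4,4,5,5-tetramethyl-1,3,2-dioxaborolan-2-yl)ethyl]-4-fluorobenzoate (racemic, not isolated) | CC(C)(C)OC(=O)c1ccc(F)c([C@H](Br)[C@H](Br)B2OC(C)(C)C(C)(C)O2)c1
F2 | step 3 | tert-butyl 3-[(Z)-2-bromoethenyl]-4-fluorobenzoate | CC(C)(C)OC(=O)c1ccc(F)c(/C=C\Br)c1
F3 | step 1 | tert-butyl 3-ethenyl-4-fluorobenzoate | C=Cc1cc(C(=O)OC(C)(C)C)ccc1F
F4 | step 2 | tert-butyl 4-fluoro-3-[(E)-2-iodoethenyl]benzoate | CC(C)(C)OC(=O)c1ccc(F)c(/C=C/I)c1
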